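The furan is disconnected at C3=C4 and C4–C5. Ring carbon C4 carries only hydrogen and sits between C3 (methyl) and C5 (pentyl), so it can be delivered as a one-carbon unit to an acyclic ether that already contains C3, C2, O1 and C5. In one operation, lithiated trimethylsilyldiazomethane turns the C3 methyl ketone of methyl 14-(hexyloxy)-15-oxohexadecanoate into an alkylidene carbene at C4, which inserts into a C–H bond of the hexyl OCH2 group and closes the 2,5-dihydrofuran ring. The precursor is assembled from monomethyl tetradecanedioate, ethynylmagnesium bromide and hexan-1-ol; dehydrogenation and saponification finish the acid.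

Key step: step 7

Remark: ring atoms are numbered O1, C2 (ester/acid chain), C3 (methyl), C4 (H), C5 (pentyl); the target has no stereocentre, so the racemic centres that appear on the way are left uncontrolled.

Step 1
Reactants: 1 14-methoxy-14-oxotetradecanoic acid (monomethyl tetradecanedioate)
Product: 2 methyl 14-hydroxytetradecanoate
Conditions: BH3·SMe2 (1.2 equiv), THF, 0 °C to rt; then MeOH
Reagents that add atoms: none
Why: Chemoselective borane reduction, in which the free acid forms an acyloxyborane that is reduced far faster than the methyl ester, so only the carboxyl group should become CH2OH; no stereocentre is formed.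

Step 2
Reactants: 2 methyl 14-hydroxytetradecanoate
Product: 3 methyl 14-oxotetradecanoate
Conditions: TEMPO (10 mol %), PhI(OAc)2 (1.1 equiv), CH2Cl2, rt
Reagents that add atoms: none
Why: TEMPO-catalysed oxoammonium oxidation with PhI(OAc)2 as terminal oxidant should stop at the aldehyde in the absence of water and leave the ester alone; no stereocentre is formed.

Step 3
Reactants: 3 methyl 14-oxotetradecanoate; 4 ethynylmagnesium bromide
Product: 5 methyl 14-hydroxyhexadec-15-ynoate (racemic)
Conditions: 4 (1.2 equiv), THF, −78 to −20 °C; then sat. aq. NH4Cl
Reagents that add atoms: ethynylmagnesium bromide (4), C#C[Mg]Br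
Why: Grignard 1,2-addition, in which the aldehyde is far more electrophilic than the methyl ester toward the weakly nucleophilic alkynyl reagent at low temperature; the new carbinol centre C14 forms as a racemate on purpose because it later becomes the sp2 ring carbon C2.

Step 4
Reactants: 6 hexan-1-ol
Product: 7 hexyl trifluoromethanesulfonate (hexyl triflate)
Conditions: Tf2O (1.05 equiv), pyridine (1.05 equiv), CH2Cl2, −20 to 0 °C; short silica plug, used at once
Reagents that add atoms: trifluoromethanesulfonic anhydride, O=S(=O)(OS(=O)(=O)C(F)(F)F)C(F)(F)F
Why: O-sulfonylation of a primary alcohol with Tf2O and pyridine at low temperature is the standard preparation of a primary alkyl triflate; no stereocentre is involved.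

Step 5
Reactants: 5 methyl 14-hydroxyhexadec-15-ynoate (racemic); 7 hexyl trifluoromethanesulfonate
Product: 8 methyl 14-(hexyloxy)hexadec-15-ynoate (racemic)
Conditions: 7 (1.5 equiv), 2,6-di-tert-butyl-4-methylpyridine (2 equiv), CH2Cl2, 0 to 40 °C
Reagents that add atoms: hexyl trifluoromethanesulfonate (7), CCCCCCOS(=O)(=O)C(F)(F)F
Why: Williamson-type SN2 O-alkylation with a primary triflate and a hindered, non-nucleophilic pyridine base needs no alkoxide, so the methyl ester and the terminal alkyne C–H should survive; the C14 centre is not touched and stays racemic.

Step 6
Reactants: 8 methyl 14-(hexyloxy)hexadec-15-ynoate (racemic)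
Product: 10 methyl 14-(hexyloxy)-15-oxohexadecanoate (racemic), via enol 9 (not isolated)
Conditions: Ph3PAuCl (2 mol %), AgOTf (2 mol %), 1,4-dioxane/H2O, 60 °C
Reagents that add atoms: water, O
Why: Gold-catalysed Markovnikov hydration of a terminal alkyne (cationic monovalent gold from Ph3PAuCl and AgOTf activates the triple bond for attack of water at the internal carbon, and enol 9 tautomerises) should give the methyl ketone under neutral conditions that spare the ether and the ester; no new stereocentre is formed.

Step 7
Reactants: 10 methyl 14-(hexyloxy)-15-oxohexadecanoate (racemic); 11 trimethylsilyldiazomethane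
Product: 15 methyl 13-(3-methyl-5-pentyl-2,5-dihydrofuran-2-yl)tridecanoate (cis/trans mixture of racemates), via lithium alkoxide adduct 12 (not isolated), via diazoalkene 13 (not isolated), via alkylidene carbene 14 (not isolated)
Conditions: 11 (1.2 equiv), n-BuLi (1.15 equiv), THF, −78 °C; then 10, −78 °C to rt
Reagents that add atoms: trimethylsilyldiazomethane (11), C[Si](C)(C)C=[N+]=[N-]
Why: Lithiated trimethylsilyldiazomethane adds to the C15 ketone to give alkoxide 12, a Peterson-type elimination of lithium trimethylsilanolate gives diazoalkene 13, and loss of N2 leaves the singlet alkylidene carbene 14, whose divalent carbon becomes ring carbon C4. The carbene inserts in a concerted manner into one C–H bond of the O–CH2 group of the hexyl ether (the O–C bond itself stays intact), which forms C4–C5 while the C3=C4 double bond is already in place. The closest known reaction type is the alkylidene carbene 1,5 C–H insertion of alpha-alkoxy ketones with lithiated trimethylsilyldiazomethane, an established entry to 2,5-dihydrofurans. The single ring, the five-membered oxygen heterocycle, is closed at carbon by C–C bond formation through the five-centre 1,5 insertion, with the carbene carbon as atom 1 and the ether methylene as atom 5. C5 becomes a new stereocentre without control relative to the racemic C2, so a cis/trans mixture is expected and accepted because step 8 flattens both centres. The step needs ketone-over-ester chemoselectivity, secured by the higher electrophilicity of the ketone at −78 °C and a slight deficit of n-BuLi, and it needs the O–CH2 site to win over the equally placed but unactivated chain methylene C12 and over a 1,2-shift, secured by the oxygen lone pair that activates the adjacent C–H bond and by the poor migratory aptitude of the two alkyl groups.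

Step 8
Reactants: 15 methyl 13-(3-methyl-5-pentyl-2,5-dihydrofuran-2-yl)tridecanoate
Product: 16 methyl 13-(3-methyl-5-pentylfuran-2-yl)tridecanoate
Conditions: DDQ (1.1 equiv), 1,4-dioxane, rt
Reagents that add atoms: none
Why: Dehydrogenation with DDQ, in which hydride abstraction from the doubly activated (allylic and alpha to oxygen) C2–H or C5–H gives a conjugated oxocarbenium ion that loses the proton at the other alpha carbon, with aromatisation as driving force; both ring stereocentres are erased.

Step 9
Reactants: 16 methyl 13-(3-methyl-5-pentylfuran-2-yl)tridecanoate
Product: 17 13-(3-methyl-5-pentylfuran-2-yl)tridecanoic acid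
Conditions: LiOH·H2O (3 equiv), THF/MeOH/H2O, rt; then 1 M HCl to pH 4, 0 °C
Reagents that add atoms: lithium hydroxide, [Li+].[OH-]
Why: Ester saponification with LiOH leaves the base-stable furan untouched, and acidification only to about pH 4 in the cold protects the acid-sensitive trialkylfuran; no stereocentre is present.

Compound list
1 | 14-methoxy-14-oxotetradecanoic acid | COC(=O)CCCCCCCCCCCCC(=O)O | starting material
2 | methyl 14-hydroxytetradecanoate | COC(=O)CCCCCCCCCCCCCO | intermediate
3 | methyl 14-oxotetradecanoate | COC(=O)CCCCCCCCCCCCC=O | intermediate
4 | ethynylmagnesium bromide | C#C[Mg]Br | starting material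
5 | methyl 14-hydroxyhexadec-15-ynoate (racemic) | COC(=O)CCCCCCCCCCCCC(O)C#C | intermediate
6 | hexan-1-ol | CCCCCCO | starting material
7 | hexyl trifluoromethanesulfonate | CCCCCCOS(=O)(=O)C(F)(F)F | intermediate
8 | methyl 14-(hexyloxy)hexadec-15-ynoate (racemic) | CCCCCCOC(C#C)CCCCCCCCCCCCC(=O)OC | intermediate
9 | methyl 14-(hexyloxy)-15-hydroxyhexadec-15-enoate (enol, racemic, not isolated) | CCCCCCOC(C(O)=C)CCCCCCCCCCCCC(=O)OC | intermediate
10 | methyl 14-(hexyloxy)-15-oxohexadecanoate (racemic) | CCCCCCOC(C(C)=O)CCCCCCCCCCCCC(=O)OC | intermediate
11 | trimethylsilyldiazomethane | C[Si](C)(C)C=[N+]=[N-] | starting material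
12 | lithium alkoxide of methyl 16-diazo-14-(hexyloxy)-15-hydroxy-15-methyl-16-(trimethylsilyl)hexadecanoate (mixture of diastereomers, not isolated) | CCCCCCOC(CCCCCCCCCCCCC(=O)OC)C(C)(O[Li])C(=[N+]=[N-])[Si](C)(C)C | intermediate
13 | methyl 16-diazo-14-(hexyloxy)-15-methylhexadec-15-enoate (diazoalkene, racemic, not isolated) | CCCCCCOC(CCCCCCCCCCCCC(=O)OC)C(C)=C=[N+]=[N-] | intermediate
14 | methyl 14-(hexyloxy)-15-methyl-16-ylidenehexadec-15-enoate (free alkylidene carbene, racemic, not isolated) | CCCCCCOC(CCCCCCCCCCCCC(=O)OC)C(C)=[C] | intermediate
15 | methyl 13-(3-methyl-5-pentyl-2,5-dihydrofuran-2-yl)tridecanoate (cis/trans mixture, each racemic) | CCCCCC1OC(CCCCCCCCCCCCC(=O)OC)C(C)=C1 | intermediate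
16 | methyl 13-(3-methyl-5-pentylfuran-2-yl)tridecanoate | CCCCCc1cc(C)c(CCCCCCCCCCCCC(=O)OC)o1 | intermediate
17 | 13-(3-methyl-5-pentylfuran-2-yl)tridecanoic acid | CCCCCc1cc(C)c(CCCCCCCCCCCCC(=O)O)o1 | target

Total steps: 9. Longest linear sequence: 8 steps (steps 1, 2, 3, 5, 6, 7, 8 and 9 from compound 1; step 4 is a one-step branch from hexan-1-ol).

Steps most likely to fail

Step 7. The carbene may insert into the unactivated chain methylene instead of the ether methylene, the lithiated reagent may enolise the alpha-alkoxy ketone, or it may add to the ester. The fallback builds the furan by a different, known ring construction and sets out from 5. Hydration with the same Ph3PAuCl/AgOTf system should give the hydroxy ketone methyl 14-hydroxy-15-oxohexadecanoate F1. Addition of hept-1-ynyllithium (hept-1-yne, n-BuLi, CeCl3, THF, −78 °C, in excess to cover the free hydroxyl) to the ketone should give the alkynediol methyl 14,15-dihydroxy-15-methyldocos-16-ynoate F2. AgNO3 on silica gel (CH2Cl2, rt) should then bring about 5-endo-dig attack of the C14 hydroxyl on the alkyne and dehydration to the furan. The route is rejoined at 16, so step 8 is bypassed as well.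

Step 5. The hindered, weakly nucleophilic propargylic hydroxyl may be alkylated too slowly, so that elimination or hydrolysis of the triflate takes over. The fallback forms the ether by reductive etherification and sets out from 5. Silylation (TMSCl, imidazole, CH2Cl2) should give methyl 14-[(trimethylsilyl)oxy]hexadec-15-ynoate F3. Treatment of F3 with hexanal, Et3SiH and catalytic TMSOTf (CH2Cl2, −78 °C) should give the hexyl ether by silane reduction of the intermediate oxocarbenium ion. The route is rejoined at 8.

Step 8. The quinone may go on to oxidise or degrade the electron-rich trialkylfuran once it has formed. The fallback keeps the furan away from any oxidant and sets out from 15. Addition of Br2 (CH2Cl2, −78 °C) to the ring alkene should give methyl 13-(3,4-dibromo-3-methyl-5-pentyloxolan-2-yl)tridecanoate F4. Double dehydrobromination with DBU (toluene, 80 °C) should then lead to the furan, since each elimination toward an alpha-oxygen hydrogen makes the remaining bromide allylic and labile. The route is rejoined at 16.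

Further compounds
F1 | step 7 | methyl 14-hydroxy-15-oxohexadecanoate (racemic) | COC(=O)CCCCCCCCCCCCC(O)C(C)=O
F2 | step 7 | methyl 14,15-dihydroxy-15-methyldocos-16-ynoate (mixture of diastereomers) | CCCCCC#CC(C)(O)C(O)CCCCCCCCCCCCC(=O)OC
F3 | step 5 | methyl 14-[(trimethylsilyl)oxy]hexadec-15-ynoate (racemic) | COC(=O)CCCCCCCCCCCCC(O[Si](C)(C)C)C#C
F4 | step 8 | methyl 13-(3,4-dibromo-3-methyl-5-pentyloxolan-2-yl)tridecanoate (mixture of diastereomers) | CCCCCC1OC(CCCCCCCCCCCCC(=O)OC)C(C)(Br)C1Br
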